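**Assumption:** the target SMILES is read as the (1R,5R,7S,8S) bicycle with a (2R) side chain; C7 prenyl and C8 homoprenyl lie anti to the C2–C4 bridge, C8 methyl syn. The drawn enol is one of the equilibrating β-triketone tautomers. Bicycle locants C1–C9 are used throughout.

**Retrosynthetic overview**
1. Target ⇐ hydroxide deprotection of a C3-aroylated methyl enol ether; the C3–aroyl bond comes from C3 lithiation and acylation with a catechol-derived acid chloride (fragment 3).
2. Key union, C5–CH2 bond: nickel-catalysed C(sp3)–C(sp3) Negishi coupling of the bridgehead iodide of the bicyclic core (fragment 1) with (S)-lavandulylzinc iodide (fragment 2).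
3. The second carbocycle (C2–C3–C4 bridge) is closed by Effenberger α,α′-annulation of a cyclohexanone silyl enol ether with malonyl dichloride; the first six-membered ring is bought as cyclohexane-1,3-dione.
4. Cyclohexanone stereocentres: C7 by palladium-catalysed decarboxylative asymmetric allylation, C8 by anti-selective methylcuprate addition after a Stork–Danheiser transposition, C1 prenyl by enolate alkylation.
5. Fragment 2 by an Evans deconjugative prenylation (valinol-derived auxiliary); fragment 3 from catechol.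

**Fragment 2: (S)-lavandulylzinc iodide**

Step 1
Reactants: 1 L-valinol [(S)-2-amino-3-methylbutan-1-ol]; 2 diethyl carbonate
Product: 3 (S)-4-isopropyloxazolidin-2-one
Conditions: K2CO3 (cat.), neat, 130 °C, EtOH distilled off
Reagents that add atoms: none
Why: Transesterification/cyclisation of the amino alcohol with the carbonate (oxazolidinone formation) gives the auxiliary with the valinol stereocentre untouched.

Step 2
Reactants: 3 (S)-4-isopropyloxazolidin-2-one; 4 3-methylbut-2-enoyl chloride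
Product: 6 (S)-4-isopropyl-3-(3-methylbut-2-enoyl)oxazolidin-2-one, via N-lithio oxazolidinone 5 (not isolated)
Conditions: n-BuLi, THF, −78 °C; then 4, −78 → 0 °C
Reagents that add atoms: none
Why: N-acylation of the lithiated oxazolidinone with the acid chloride (standard Evans imide formation).

Step 3
Reactants: 6 (S)-4-isopropyl-3-(3-methylbut-2-enoyl)oxazolidin-2-one; 7 prenyl bromide (1-bromo-3-methylbut-2-ene)
Product: 9 (S)-4-isopropyl-3-[(S)-5-methyl-2-(prop-1-en-2-yl)hex-4-enoyl]oxazolidin-2-one, via sodium dienolate 8 (not isolated)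
Conditions: NaN(SiMe3)2, THF, −78 °C; then 7, −78 → −40 °C
Reagents that add atoms: none
Why: Evans asymmetric alkylation in its deconjugative form: γ-deprotonation gives the chelated Z(O) dienolate, which is prenylated at the α-carbon on the face opposite the isopropyl group, setting the (S) lavandulyl stereocentre (expected dr ≥ 95:5, minor isomer removed by chromatography).

Step 4
Reactants: 9 (S)-4-isopropyl-3-[(S)-5-methyl-2-(prop-1-en-2-yl)hex-4-enoyl]oxazolidin-2-one
Product: 10 (S)-lavandulol [(S)-5-methyl-2-(prop-1-en-2-yl)hex-4-en-1-ol]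
Conditions: LiBH4, H2O (1 equiv), Et2O, 0 °C
Reagents that add atoms: none
Why: Reductive cleavage of the imide releases the primary alcohol without touching the β,γ-alkene or the α-stereocentre and returns the auxiliary.

Step 5
Reactants: 10 (S)-lavandulol
Product: 11 (S)-lavandulyl iodide [(S)-5-(iodomethyl)-2,6-dimethylhepta-2,6-diene]
Conditions: I2, PPh3, imidazole, CH2Cl2, 0 → 23 °C
Reagents that add atoms: iodine, II
Why: Appel-type iodination of a primary alcohol (SN2 at CH2; the stereocentre is not involved).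

Step 6
Reactants: 11 (S)-lavandulyl iodide
Product: 12 (S)-lavandulylzinc iodide [(S)-(5-methyl-2-(prop-1-en-2-yl)hex-4-en-1-yl)zinc iodide as its LiCl-complexed THF solution]
Conditions: Zn dust (activated by BrCH2CH2Br and Me3SiCl), LiCl, THF, 40 °C; titrated, used as solution
Reagents that add atoms: zinc, [Zn]
Why: Direct insertion of LiCl-activated zinc into a primary alkyl iodide (Knochel-type organozinc formation); the stereocentre β to zinc is not involved.

**Fragment 3: protected aroyl chloride**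

Step 7
Reactants: 13 catechol
Product: 14 4-bromobenzene-1,2-diol
Conditions: N-bromosuccinimide, HBF4·OEt2 (cat.), MeCN, −30 → 23 °C
Reagents that add atoms: N-bromosuccinimide, O=C1CCC(=O)N1Br
Why: Electrophilic aromatic monobromination para to one hydroxyl group.

Step 8
Reactants: 14 4-bromobenzene-1,2-diol
Product: 15 4-bromo-1,2-bis(tert-butyldimethylsilyloxy)benzene
Conditions: t-BuMe2SiCl, imidazole, DMF, 23 °C
Reagents that add atoms: tert-butyldimethylsilyl chloride, CC(C)(C)[Si](C)(C)Cl
Why: Imidazole-mediated silyl ether formation masks both phenols for the organolithium steps.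

Step 9
Reactants: 15 4-bromo-1,2-bis(tert-butyldimethylsilyloxy)benzene
Product: 17 3,4-bis(tert-butyldimethylsilyloxy)benzoic acid, via aryllithium 16 (not isolated)
Conditions: n-BuLi, THF, −78 °C; CO2 (g), −78 → 0 °C; 1 M HCl, 0 °C
Reagents that add atoms: carbon dioxide, O=C=O
Why: Bromine–lithium exchange followed by carboxylation of the aryllithium (no ortho silyloxy group, so no silyl migration).

Step 10
Reactants: 17 3,4-bis(tert-butyldimethylsilyloxy)benzoic acid
Product: 18 3,4-bis(tert-butyldimethylsilyloxy)benzoyl chloride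
Conditions: (COCl)2, DMF (cat.), CH2Cl2, 0 → 23 °C; evaporated, used crude
Reagents that add atoms: oxalyl chloride, ClC(=O)C(=O)Cl
Why: Acid chloride formation through the Vilsmeier-type chloroiminium; aryl silyl ethers tolerate these conditions.

**Fragment 1: bicyclic core and bridgehead iodide**

Step 11
Reactants: 19 cyclohexane-1,3-dione; 20 thiophenol
Product: 21 3-(phenylthio)cyclohex-2-en-1-one
Conditions: p-TsOH·H2O (cat.), toluene, reflux, Dean–Stark
Reagents that add atoms: none
Why: Acid-catalysed condensation of the 1,3-dione with the thiol (vinylogous thioester formation) driven by azeotropic water removal.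

Step 12
Reactants: 21 3-(phenylthio)cyclohex-2-en-1-one; 22 allyl chloroformate
Product: 24 allyl 5-(phenylthio)cyclohexa-1,5-dien-1-yl carbonate, via sodium dienolate 23 (not isolated)
Conditions: NaN(SiMe3)2, TMEDA, THF, −78 °C; then 22, −78 °C
Reagents that add atoms: none
Why: Kinetic α′-deprotonation and O-acylation of the amine-solvated sodium dienolate by the hard chloroformate (enol carbonate formation).

Step 13
Reactants: 24 allyl 5-(phenylthio)cyclohexa-1,5-dien-1-yl carbonate
Product: 25 (R)-6-allyl-3-(phenylthio)cyclohex-2-en-1-one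
Conditions: Pd2(dba)3·CHCl3 (2.5 mol %), (R,R)-ANDEN-phenyl Trost ligand [N,N′-(9,10-dihydro-9,10-ethanoanthracene-11,12-diyl)bis(2-diphenylphosphinobenzamide)] (5.5 mol %), 1,4-dioxane, 23 °C
Reagents that add atoms: none
Why: Palladium-catalysed decarboxylative asymmetric allylic alkylation (Tsuji–Trost type): ionisation and loss of CO2 give a ligand-bound π-allylpalladium/enolate pair that recombines to set the tertiary α′-stereocentre (future C7) as R; the ligand antipode is assigned by analogy and is exchanged for its mirror image if the first run gives the S ketone.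

Step 14
Reactants: 25 (R)-6-allyl-3-(phenylthio)cyclohex-2-en-1-one; 26 2-methylbut-2-ene
Product: 27 (R)-6-(3-methylbut-2-en-1-yl)-3-(phenylthio)cyclohex-2-en-1-one
Conditions: second-generation Grubbs catalyst RuCl2(=CHPh)(PCy3)(H2IMes) (5 mol %), 26 as co-solvent, CH2Cl2, 40 °C
Reagents that add atoms: none
Why: Olefin cross-metathesis turns the terminal allyl group into prenyl; it is run here, before the homoprenyl chain is present, so that no ring-closing metathesis can compete, and the conjugated vinyl sulfide and the stereocentre are untouched.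

Step 15
Reactants: 27 (R)-6-(3-methylbut-2-en-1-yl)-3-(phenylthio)cyclohex-2-en-1-one; 28 5-bromo-2-methylpent-2-ene
Product: 31 (R)-4-(3-methylbut-2-en-1-yl)-3-(4-methylpent-3-en-1-yl)cyclohex-2-en-1-one, via Grignard reagent 29 (not isolated), via tertiary allylic alcohol 30 (not isolated)
Conditions: 28, Mg, THF, 40 °C; CeCl3, −78 °C; then 27, −78 → 0 °C; then 1 M HCl, THF, 23 °C
Reagents that add atoms: water, O
Why: Stork–Danheiser-type 1,3-carbonyl transposition: CeCl3-promoted 1,2-addition of the Grignard reagent avoids enolisation of the α′-stereocentre, and acid then ionises the allylic alcohol and hydrolyses the thioenol ether to the transposed enone, in which the stereocentre has become the γ-carbon.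

Step 16
Reactants: 31 (R)-4-(3-methylbut-2-en-1-yl)-3-(4-methylpent-3-en-1-yl)cyclohex-2-en-1-one
Product: 32 trimethyl{[(3S,4R)-3-methyl-4-(3-methylbut-2-en-1-yl)-3-(4-methylpent-3-en-1-yl)cyclohex-1-en-1-yl]oxy}silane
Conditions: Me2CuLi (from CuI and MeLi), Me3SiCl, Et2O/THF, −78 → −20 °C; Et3N, aq. NaHCO3
Reagents that add atoms: lithium dimethylcuprate, [Li+].C[Cu-]C; chlorotrimethylsilane, C[Si](C)(C)Cl
Why: Cuprate conjugate addition with in situ silylation: methyl adds anti to the pseudoaxial C4 prenyl group of the 3,4-disubstituted enone, setting the quaternary centre (future C8) with methyl trans to prenyl, and the regiodefined enolate is stored as its silyl enol ether.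

Step 17
Reactants: 32 trimethylsilyl enol ether; 7 prenyl bromide
Product: 34 (3S,4R)-3-methyl-2,4-bis(3-methylbut-2-en-1-yl)-3-(4-methylpent-3-en-1-yl)cyclohexan-1-one (C2 epimers), via lithium enolate 33 (not isolated)
Conditions: MeLi, THF, 0 °C; then 7, HMPA, −78 → 0 °C
Reagents that add atoms: none
Why: Regiospecific lithium enolate generation by Si–O cleavage and C-alkylation with the allylic bromide; the C2 configuration is inconsequential because this carbon is re-enolised in step 19.

Step 18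
Reactants: 34 (3S,4R)-3-methyl-2,4-bis(3-methylbut-2-en-1-yl)-3-(4-methylpent-3-en-1-yl)cyclohexan-1-one
Product: 36 tert-butyl(dimethyl){[(4S,5S)-5-methyl-4,6-bis(3-methylbut-2-en-1-yl)-5-(4-methylpent-3-en-1-yl)cyclohex-1-en-1-yl]oxy}silane (C6 epimers), via lithium enolate 35 (not isolated)
Conditions: LiN(iPr)2, THF, −78 °C; t-BuMe2SiCl, HMPA, −78 → 23 °C
Reagents that add atoms: tert-butyldimethylsilyl chloride, CC(C)(C)[Si](C)(C)Cl
Why: Kinetic deprotonation at the unhindered CH2 and O-silylation give the less substituted silyl enol ether.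

Step 19
Reactants: 36 tert-butyldimethylsilyl enol ether; 37 malonyl dichloride
Product: 39 (1S,5R,7S,8S)-4-hydroxy-8-methyl-1,7-bis(3-methylbut-2-en-1-yl)-8-(4-methylpent-3-en-1-yl)bicyclo[3.3.1]non-3-ene-2,9-dione, via acyl chloride 38 (not isolated)
Conditions: Et2O, −20 → 23 °C, 24 h; then KOH, BnEt3NCl, H2O, 23 °C; then HCl to pH 3
Reagents that add atoms: none
Why: Effenberger α,α′-annulation: the enol ether is C-acylated at the CH carbon, the acyl ketone enolises toward the prenyl-bearing carbon and closes onto the second acid chloride; the three-carbon bridge must span both α-carbons diaxially and forms on the face opposite the C7 prenyl group (which stays equatorial), which sets C1 and C5 (a modest yield of about 25–35 % is expected).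

Step 20
Reactants: 39 bicyclic enol-dione
Product: 40 (1S,5R,7S,8S)-4-methoxy-8-methyl-1,7-bis(3-methylbut-2-en-1-yl)-8-(4-methylpent-3-en-1-yl)bicyclo[3.3.1]non-3-ene-2,9-dione
Conditions: Me2SO4, K2CO3, acetone, 56 °C; chromatography
Reagents that add atoms: dimethyl sulfate, COS(=O)(=O)OC
Why: O-Methylation of the vinylogous acid, expected mainly at the oxygen remote from the congested C1/C8 quaternary centres; the minor regioisomer is separated and recycled to 39 by hydrolysis.

Step 21
Reactants: 40 methyl enol ether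
Product: 42 (1S,5S,7S,8S)-5-iodo-4-methoxy-8-methyl-1,7-bis(3-methylbut-2-en-1-yl)-8-(4-methylpent-3-en-1-yl)bicyclo[3.3.1]non-3-ene-2,9-dione, via bridgehead organolithium 41 (not isolated)
Conditions: LiN(iPr)2, THF, −78 °C; I2, −78 → 0 °C
Reagents that add atoms: iodine, II
Why: Bridgehead deprotonation (C5–H is acidified inductively by the C9 ketone and the C4 enol ether carbon) and iodination of the bridgehead organolithium; the cage fixes the C5 configuration.

**Union and endgame**

Step 22
Reactants: 42 bridgehead iodide; 12 (S)-lavandulylzinc iodide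
Product: 43 (1S,5R,7S,8S)-4-methoxy-8-methyl-1,7-bis(3-methylbut-2-en-1-yl)-5-[(2R)-5-methyl-2-(prop-1-en-2-yl)hex-4-en-1-yl]-8-(4-methylpent-3-en-1-yl)bicyclo[3.3.1]non-3-ene-2,9-dione
Conditions: NiCl2(MeOCH2CH2OMe) (10 mol %), 4,4′,4″-tri-tert-butyl-2,2′:6′,2″-terpyridine (12 mol %), 12 (2 equiv), N,N-dimethylacetamide/THF, 0 → 23 °C
Reagents that add atoms: none
Why: Proposed new method: nickel-catalysed C(sp3)–C(sp3) Negishi coupling of a bridgehead tertiary α-iodo ketone with a β-branched primary alkylzinc, forming the C5 quaternary centre; a monovalent nickel–alkyl species formed by transmetalation abstracts iodine from 42 to give the pyramidal, unshielded bridgehead radical (the radical that is already known to be trapped by allylstannanes on such cages), which recombines with nickel, and the trivalent dialkylnickel then reductively eliminates because the bridgehead partner cannot undergo β-hydride elimination (Bredt) and the tridentate ligand blocks it on the lavandulyl side; the cage enforces retention at C5 and the side-chain stereocentre, β to zinc, is not touched; the closest known reaction type is the nickel/terpyridine- or pybox-catalysed alkyl–alkyl Negishi coupling of secondary alkyl halides and secondary α-halo ketones.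

Step 23
Reactants: 43 coupled methyl enol ether; 18 3,4-bis(tert-butyldimethylsilyloxy)benzoyl chloride
Product: 45 (1R,5R,7S,8S)-3-[3,4-bis(tert-butyldimethylsilyloxy)benzoyl]-4-methoxy-8-methyl-1,7-bis(3-methylbut-2-en-1-yl)-5-[(2R)-5-methyl-2-(prop-1-en-2-yl)hex-4-en-1-yl]-8-(4-methylpent-3-en-1-yl)bicyclo[3.3.1]non-3-ene-2,9-dione, via C3 vinyllithium 44 (not isolated)
Conditions: lithium 2,2,6,6-tetramethylpiperidide, THF, −78 °C; then 18, −78 → −20 °C
Reagents that add atoms: none
Why: Vinylic lithiation at C3 (α-carbon of the vinylogous ester, the only acidic C–H left) followed by C-acylation with the aroyl chloride.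

Step 24
Reactants: 45 protected precursor
Product: 46 target, (1R,5R,7S,8S)-3-(3,4-dihydroxybenzoyl)-4-hydroxy-8-methyl-1,7-bis(3-methylbut-2-en-1-yl)-5-[(2R)-5-methyl-2-(prop-1-en-2-yl)hex-4-en-1-yl]-8-(4-methylpent-3-en-1-yl)bicyclo[3.3.1]non-3-ene-2,9-dione
Conditions: LiOH·H2O, 1,4-dioxane/H2O (degassed, Ar), 90 °C; then 1 M HCl to pH 3, 0 °C
Reagents that add atoms: lithium hydroxide, [Li+].[OH-]
Why: Hydroxide cleaves the vinylogous methyl ester by conjugate addition–elimination and both aryl silyl ethers by attack at silicon, and cold acidification gives the enolised β-triketone without strong acid that would cyclise the prenyl groups; no stereocentre is affected.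

**Compound list**
1 | L-valinol, (S)-2-amino-3-methylbutan-1-ol | CC(C)[C@H](N)CO | starting material
2 | diethyl carbonate | CCOC(=O)OCC | starting material
3 | (S)-4-isopropyloxazolidin-2-one | CC(C)[C@H]1COC(=O)N1 | intermediate
4 | 3-methylbut-2-enoyl chloride | CC(C)=CC(=O)Cl | starting material
5 | lithium salt of (S)-4-isopropyloxazolidin-2-one | CC(C)[C@H]1COC(=O)N1[Li] | intermediate
6 | (S)-4-isopropyl-3-(3-methylbut-2-enoyl)oxazolidin-2-one | CC(C)=CC(=O)N1C(=O)OC[C@@H]1C(C)C | intermediate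
7 | prenyl bromide, 1-bromo-3-methylbut-2-ene | CC(C)=CCBr | starting material
8 | sodium Z(O)-dienolate of 6 | C=C(C)/C=C(\O[Na])N1C(=O)OC[C@@H]1C(C)C | intermediate
9 | (S)-4-isopropyl-3-[(S)-5-methyl-2-(prop-1-en-2-yl)hex-4-enoyl]oxazolidin-2-one | C=C(C)[C@H](CC=C(C)C)C(=O)N1C(=O)OC[C@@H]1C(C)C | intermediate
10 | (S)-lavandulol, (S)-5-methyl-2-(prop-1-en-2-yl)hex-4-en-1-ol | C=C(C)[C@H](CC=C(C)C)CO | intermediate
11 | (S)-lavandulyl iodide, (S)-5-(iodomethyl)-2,6-dimethylhepta-2,6-diene | C=C(C)[C@H](CC=C(C)C)CI | intermediate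
12 | (S)-lavandulylzinc iodide | C=C(C)[C@H](CC=C(C)C)C[Zn]I | intermediate
13 | catechol | Oc1ccccc1O | starting material
14 | 4-bromobenzene-1,2-diol | Oc1ccc(Br)cc1O | intermediate
15 | 4-bromo-1,2-bis(tert-butyldimethylsilyloxy)benzene | CC(C)(C)[Si](C)(C)Oc1ccc(Br)cc1O[Si](C)(C)C(C)(C)C | intermediate
16 | 3,4-bis(tert-butyldimethylsilyloxy)phenyllithium | [Li]c1ccc(O[Si](C)(C)C(C)(C)C)c(O[Si](C)(C)C(C)(C)C)c1 | intermediate
17 | 3,4-bis(tert-butyldimethylsilyloxy)benzoic acid | OC(=O)c1ccc(O[Si](C)(C)C(C)(C)C)c(O[Si](C)(C)C(C)(C)C)c1 | intermediate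
18 | 3,4-bis(tert-butyldimethylsilyloxy)benzoyl chloride | ClC(=O)c1ccc(O[Si](C)(C)C(C)(C)C)c(O[Si](C)(C)C(C)(C)C)c1 | intermediate
19 | cyclohexane-1,3-dione | O=C1CCCC(=O)C1 | starting material
20 | thiophenol | Sc1ccccc1 | starting material
21 | 3-(phenylthio)cyclohex-2-en-1-one | O=C1C=C(Sc2ccccc2)CCC1 | intermediate
22 | allyl chloroformate | C=CCOC(=O)Cl | starting material
23 | sodium 5-(phenylthio)cyclohexa-1,5-dien-1-olate | [Na]OC1=CCCC(Sc2ccccc2)=C1 | intermediate
24 | allyl 5-(phenylthio)cyclohexa-1,5-dien-1-yl carbonate | C=CCOC(=O)OC1=CCCC(Sc2ccccc2)=C1 | intermediate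
25 | (R)-6-allyl-3-(phenylthio)cyclohex-2-en-1-one | C1C[C@H](CC=C)C(=O)C=C1Sc1ccccc1 | intermediate
26 | 2-methylbut-2-ene | CC=C(C)C | starting material
27 | (R)-6-(3-methylbut-2-en-1-yl)-3-(phenylthio)cyclohex-2-en-1-one | C1C[C@H](CC=C(C)C)C(=O)C=C1Sc1ccccc1 | intermediate
28 | 5-bromo-2-methylpent-2-ene | CC(C)=CCCBr | starting material
29 | (4-methylpent-3-en-1-yl)magnesium bromide | CC(C)=CCC[Mg]Br | intermediate
30 | (6R)-6-(3-methylbut-2-en-1-yl)-1-(4-methylpent-3-en-1-yl)-3-(phenylthio)cyclohex-2-en-1-ol (C1 epimers) | C1C[C@H](CC=C(C)C)C(O)(CCC=C(C)C)C=C1Sc1ccccc1 | intermediate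
31 | (R)-4-(3-methylbut-2-en-1-yl)-3-(4-methylpent-3-en-1-yl)cyclohex-2-en-1-one | C1C[C@H](CC=C(C)C)C(CCC=C(C)C)=CC1=O | intermediate
32 | trimethyl{[(3S,4R)-3-methyl-4-(3-methylbut-2-en-1-yl)-3-(4-methylpent-3-en-1-yl)cyclohex-1-en-1-yl]oxy}silane | C1C[C@H](CC=C(C)C)[C@](C)(CCC=C(C)C)C=C1O[Si](C)(C)C | intermediate
33 | lithium (3S,4R)-3-methyl-4-(3-methylbut-2-en-1-yl)-3-(4-methylpent-3-en-1-yl)cyclohex-1-en-1-olate | C1C[C@H](CC=C(C)C)[C@](C)(CCC=C(C)C)C=C1O[Li] | intermediate
34 | (3S,4R)-3-methyl-2,4-bis(3-methylbut-2-en-1-yl)-3-(4-methylpent-3-en-1-yl)cyclohexan-1-one (C2 epimers) | C1C[C@H](CC=C(C)C)[C@](C)(CCC=C(C)C)C(CC=C(C)C)C1=O | intermediate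
35 | lithium (4S,5S)-5-methyl-4,6-bis(3-methylbut-2-en-1-yl)-5-(4-methylpent-3-en-1-yl)cyclohex-1-en-1-olate (C6 epimers) | C1[C@H](CC=C(C)C)[C@](C)(CCC=C(C)C)C(CC=C(C)C)C(O[Li])=C1 | intermediate
36 | tert-butyl(dimethyl){[(4S,5S)-5-methyl-4,6-bis(3-methylbut-2-en-1-yl)-5-(4-methylpent-3-en-1-yl)cyclohex-1-en-1-yl]oxy}silane (C6 epimers) | C1[C@H](CC=C(C)C)[C@](C)(CCC=C(C)C)C(CC=C(C)C)C(O[Si](C)(C)C(C)(C)C)=C1 | intermediate
37 | malonyl dichloride | ClC(=O)CC(=O)Cl | starting material
38 | 3-[(4S,5S)-4-methyl-3,5-bis(3-methylbut-2-en-1-yl)-4-(4-methylpent-3-en-1-yl)-2-oxocyclohexyl]-3-oxopropanoyl chloride (C1 and C3 epimers) | C1(C(=O)CC(=O)Cl)C[C@H](CC=C(C)C)[C@](C)(CCC=C(C)C)C(CC=C(C)C)C1=O | intermediate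
39 | (1S,5R,7S,8S)-4-hydroxy-8-methyl-1,7-bis(3-methylbut-2-en-1-yl)-8-(4-methylpent-3-en-1-yl)bicyclo[3.3.1]non-3-ene-2,9-dione | [C@@H]12C[C@H](CC=C(C)C)[C@](C)(CCC=C(C)C)[C@@](CC=C(C)C)(C(=O)C=C1O)C2=O | intermediate
40 | (1S,5R,7S,8S)-4-methoxy-8-methyl-1,7-bis(3-methylbut-2-en-1-yl)-8-(4-methylpent-3-en-1-yl)bicyclo[3.3.1]non-3-ene-2,9-dione | [C@@H]12C[C@H](CC=C(C)C)[C@](C)(CCC=C(C)C)[C@@](CC=C(C)C)(C(=O)C=C1OC)C2=O | intermediate
41 | C5 bridgehead lithio derivative of 40 | [Li][C@@]12C[C@H](CC=C(C)C)[C@](C)(CCC=C(C)C)[C@@](CC=C(C)C)(C(=O)C=C1OC)C2=O | intermediate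
42 | (1S,5S,7S,8S)-5-iodo-4-methoxy-8-methyl-1,7-bis(3-methylbut-2-en-1-yl)-8-(4-methylpent-3-en-1-yl)bicyclo[3.3.1]non-3-ene-2,9-dione | I[C@@]12C[C@H](CC=C(C)C)[C@](C)(CCC=C(C)C)[C@@](CC=C(C)C)(C(=O)C=C1OC)C2=O | intermediate
43 | (1S,5R,7S,8S)-4-methoxy-8-methyl-1,7-bis(3-methylbut-2-en-1-yl)-5-[(2R)-5-methyl-2-(prop-1-en-2-yl)hex-4-en-1-yl]-8-(4-methylpent-3-en-1-yl)bicyclo[3.3.1]non-3-ene-2,9-dione | C=C(C)[C@H](CC=C(C)C)C[C@@]12C[C@H](CC=C(C)C)[C@](C)(CCC=C(C)C)[C@@](CC=C(C)C)(C(=O)C=C1OC)C2=O | intermediate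
44 | C3 lithio derivative of 43 | C=C(C)[C@H](CC=C(C)C)C[C@@]12C[C@H](CC=C(C)C)[C@](C)(CCC=C(C)C)[C@@](CC=C(C)C)(C(=O)C([Li])=C1OC)C2=O | intermediate
45 | (1R,5R,7S,8S)-3-[3,4-bis(tert-butyldimethylsilyloxy)benzoyl]-4-methoxy-8-methyl-1,7-bis(3-methylbut-2-en-1-yl)-5-[(2R)-5-methyl-2-(prop-1-en-2-yl)hex-4-en-1-yl]-8-(4-methylpent-3-en-1-yl)bicyclo[3.3.1]non-3-ene-2,9-dione | C=C(C)[C@H](CC=C(C)C)C[C@@]12C[C@H](CC=C(C)C)[C@](C)(CCC=C(C)C)[C@@](CC=C(C)C)(C(=O)C(C(=O)c3ccc(O[Si](C)(C)C(C)(C)C)c(O[Si](C)(C)C(C)(C)C)c3)=C1OC)C2=O | intermediate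
46 | CNP0241026.2, (1R,5R,7S,8S)-3-(3,4-dihydroxybenzoyl)-4-hydroxy-8-methyl-1,7-bis(3-methylbut-2-en-1-yl)-5-[(2R)-5-methyl-2-(prop-1-en-2-yl)hex-4-en-1-yl]-8-(4-methylpent-3-en-1-yl)bicyclo[3.3.1]non-3-ene-2,9-dione | C=C(C)[C@H](CC=C(C)C)C[C@@]12C[C@H](CC=C(C)C)[C@](C)(CCC=C(C)C)[C@@](CC=C(C)C)(C(=O)C(C(=O)c3ccc(O)c(O)c3)=C1O)C2=O | target

**Step count**
Total steps: 24 (fragment 2: steps 1–6; fragment 3: steps 7–10; core and endgame: steps 11–24).
Longest linear sequence: 14 steps (steps 11–24, from cyclohexane-1,3-dione 19 to 46).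

**Steps most likely to fail, with fallbacks**

Step 22 (proposed nickel-catalysed bridgehead Negishi coupling). Likely failure modes are reduction of 42 back to 40 or β-hydride elimination on the lavandulyl side. The fallback uses known chemistry, sets out from 40 (together with alcohol 10) and comes back at 43. Alcohol 10 is converted with Tf2O and 2,6-lutidine (CH2Cl2, −78 °C) into (S)-lavandulyl triflate F1. Bridgehead organolithium 41, made from 40 with LiN(iPr)2 as in step 21, is then alkylated directly with F1 (THF/HMPA, −78 → −20 °C). This is the classical bridgehead-anion alkylation that works with allylic bromides on this ring system, here with a primary triflate to offset the β-branching; it gives 43 without passing through 42 and 12.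

Step 19 (Effenberger annulation; two adjacent quaternary centres are formed and yields of this reaction are intrinsically low). The fallback sets out from 36 and comes back at 39, building the bridge stepwise.
- Mukaiyama–Michael addition of 36 to acrolein (t-BuMe2SiOTf cat., CH2Cl2, −78 °C, aqueous work-up) gives keto aldehyde F2.
- Intramolecular aldol closure from the prenyl-bearing α-carbon onto the aldehyde (aq. HCl/THF) gives bicyclic ketol F3, with the bridge again forced diaxial and anti to the C7 prenyl group.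
- Dess–Martin oxidation gives the 2,9-dione F4.
- Dehydrogenation with IBX (DMSO, 70 °C; C3 is the only enolisable position) gives enone F5.
- Nucleophilic epoxidation (t-BuOOH, benzyltrimethylammonium hydroxide, THF) gives epoxy ketone F6, leaving the prenyl alkenes untouched.
- Isomerisation of the α,β-epoxy ketone to the β-diketone with Pd(PPh3)4 and 1,2-bis(diphenylphosphino)ethane (zerovalent palladium, toluene, 80 °C) delivers 39.

Step 21 (bridgehead iodination; the competing site is the C3 vinylic C–H). The fallback sets out from 40 and comes back at 43, using a blocking group.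
- Treating 40 with LiN(iPr)2 and Me3SiCl (THF, −78 °C) silylates whichever site is lithiated first, C3, to give the C3-silylated enol ether F7.
- A second LiN(iPr)2/I2 sequence can then only give the C3-silylated bridgehead iodide F8.
- F8 is coupled with 12 under the conditions of step 22 to give the C3-silylated coupling product F9.
- Bu4NF/AcOH (THF, 0 °C) removes the vinyl silane and returns 43.

**Further compounds**
F1 | step 22 | (S)-5-methyl-2-(prop-1-en-2-yl)hex-4-en-1-yl trifluoromethanesulfonate | C=C(C)[C@H](CC=C(C)C)COS(=O)(=O)C(F)(F)F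
F2 | step 19 | 3-[(4S,5S)-4-methyl-3,5-bis(3-methylbut-2-en-1-yl)-4-(4-methylpent-3-en-1-yl)-2-oxocyclohexyl]propanal (C1 and C3 epimers) | O=CCCC1C[C@H](CC=C(C)C)[C@](C)(CCC=C(C)C)C(CC=C(C)C)C1=O
F3 | step 19 | 2-hydroxy-8-methyl-1,7-bis(3-methylbut-2-en-1-yl)-8-(4-methylpent-3-en-1-yl)bicyclo[3.3.1]nonan-9-one, ring stereocentres as in 39, C2 epimers | [C@@H]12C[C@H](CC=C(C)C)[C@](C)(CCC=C(C)C)[C@@](CC=C(C)C)(C(O)CC1)C2=O
F4 | step 19 | 8-methyl-1,7-bis(3-methylbut-2-en-1-yl)-8-(4-methylpent-3-en-1-yl)bicyclo[3.3.1]nonane-2,9-dione, ring stereocentres as in 39 | [C@@H]12C[C@H](CC=C(C)C)[C@](C)(CCC=C(C)C)[C@@](CC=C(C)C)(C(=O)CC1)C2=O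
F5 | step 19 | 8-methyl-1,7-bis(3-methylbut-2-en-1-yl)-8-(4-methylpent-3-en-1-yl)bicyclo[3.3.1]non-3-ene-2,9-dione, ring stereocentres as in 39 | [C@@H]12C[C@H](CC=C(C)C)[C@](C)(CCC=C(C)C)[C@@](CC=C(C)C)(C(=O)C=C1)C2=O
F6 | step 19 | 3,4-epoxy-8-methyl-1,7-bis(3-methylbut-2-en-1-yl)-8-(4-methylpent-3-en-1-yl)bicyclo[3.3.1]nonane-2,9-dione, ring stereocentres as in 39, epoxide on the exo face | [C@@H]12C[C@H](CC=C(C)C)[C@](C)(CCC=C(C)C)[C@@](CC=C(C)C)(C(=O)C3OC31)C2=O
F7 | step 21 | 3-trimethylsilyl derivative of 40 | [C@@H]12C[C@H](CC=C(C)C)[C@](C)(CCC=C(C)C)[C@@](CC=C(C)C)(C(=O)C([Si](C)(C)C)=C1OC)C2=O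
F8 | step 21 | 3-trimethylsilyl derivative of 42 | I[C@@]12C[C@H](CC=C(C)C)[C@](C)(CCC=C(C)C)[C@@](CC=C(C)C)(C(=O)C([Si](C)(C)C)=C1OC)C2=O
F9 | step 21 | 3-trimethylsilyl derivative of 43 | C=C(C)[C@H](CC=C(C)C)C[C@@]12C[C@H](CC=C(C)C)[C@](C)(CCC=C(C)C)[C@@](CC=C(C)C)(C(=O)C([Si](C)(C)C)=C1OC)C2=O
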